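## Retrosynthetic overview

1. The pyranone ring (ring C) is closed last. Its O1–C2 bond and the C3 stereocentre come from a catalytic asymmetric intramolecular oxa-Michael addition/enantioselective protonation of a bisphenolic α-aryl enone, 1-(ring A)-2-(ring B)prop-2-en-1-one.
2. The free enone is released from its bis-silyl ether with fluoride under non-basic conditions; its =CH2 carbon comes from Mannich α-methylenation of a deoxybenzoin.
3. The deoxybenzoin (ring A–CO–CH2–ring B) comes from Pd-catalysed α-arylation of a silylated ring A methyl ketone with a silylated ring B bromide.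
4. The ring A ketone comes from Stille prenylation of 5-bromo-2-hydroxy-4-methoxyacetophenone; ring B comes from 2-bromo-5-methoxyphenol.
5. Order of ring formation: rings A and B are bought as benzenes; ring C is the only ring made, in the final step.

Assumption: the three building blocks are taken as catalogue chemicals, and the squaramide is defined as the pseudo-enantiomer, quinine- or quinidine-derived, that gives the (S) product in a test run.

## Route

Step 1
Reactants: 1 1-(5-bromo-2-hydroxy-4-methoxyphenyl)ethan-1-one; 2 tributyl(3-methylbut-2-en-1-yl)stannane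
Product: 3 1-[2-hydroxy-4-methoxy-5-(3-methylbut-2-en-1-yl)phenyl]ethan-1-one
Conditions: Pd(PPh3)4 (5 mol%), DMF, 95 °C
Reagents that add atoms: none
Why: Stille cross-coupling of the aryl bromide with the allylic stannane is neutral, so the chelated phenol and the ketone survive, and bond formation at the unsubstituted tin-bearing CH2 gives the linear prenyl group.

Step 2
Reactants: 3 1-[2-hydroxy-4-methoxy-5-(3-methylbut-2-en-1-yl)phenyl]ethan-1-one
Product: 4 1-[4-methoxy-5-(3-methylbut-2-en-1-yl)-2-(triisopropylsilyloxy)phenyl]ethan-1-one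
Conditions: i-Pr3SiOTf (1.2 equiv), 2,6-lutidine (2 equiv), CH2Cl2, 0 °C to rt
Reagents that add atoms: triisopropylsilyl trifluoromethanesulfonate, CC(C)[Si](OS(=O)(=O)C(F)(F)F)(C(C)C)C(C)C
Why: O-silylation of the hydrogen-bonded phenol with a silyl triflate; the bulky triisopropylsilyl group is chosen to resist base and O-to-O migration in the enolate step that follows.

Step 3
Reactants: 5 2-bromo-5-methoxyphenol
Product: 6 (2-bromo-5-methoxyphenoxy)(tert-butyl)dimethylsilane
Conditions: t-BuMe2SiCl (1.2 equiv), imidazole (2.5 equiv), DMF, rt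
Reagents that add atoms: tert-butyldimethylsilyl chloride, CC(C)(C)[Si](C)(C)Cl
Why: Imidazole-promoted silylation of a phenol; the silyl ether keeps the electron-rich ring B phenol out of the later Mannich step and prevents acid-induced benzofuran formation from the 2-hydroxybenzyl ketone.

Step 4
Reactants: 4 1-[4-methoxy-5-(3-methylbut-2-en-1-yl)-2-(triisopropylsilyloxy)phenyl]ethan-1-one; 6 (2-bromo-5-methoxyphenoxy)(tert-butyl)dimethylsilane
Product: 7 2-[2-(tert-butyldimethylsilyloxy)-4-methoxyphenyl]-1-[4-methoxy-5-(3-methylbut-2-en-1-yl)-2-(triisopropylsilyloxy)phenyl]ethan-1-one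
Conditions: Pd2(dba)3 (2 mol%), XPhos (8 mol%), K3PO4 (2.5 equiv), toluene, 80 °C
Reagents that add atoms: none
Why: Palladium-catalysed ketone α-arylation (Buchwald–Hartwig type) of the methyl ketone stops at mono-arylation with an ortho-substituted bromide, and the weak phosphate base leaves both aryl silyl ethers and the prenyl olefin intact.

Step 5
Reactants: 7 2-[2-(tert-butyldimethylsilyloxy)-4-methoxyphenyl]-1-[4-methoxy-5-(3-methylbut-2-en-1-yl)-2-(triisopropylsilyloxy)phenyl]ethan-1-one
Product: 9 2-[2-(tert-butyldimethylsilyloxy)-4-methoxyphenyl]-1-[4-methoxy-5-(3-methylbut-2-en-1-yl)-2-(triisopropylsilyloxy)phenyl]prop-2-en-1-one, via Mannich base 8 (not isolated)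
Conditions: (CH2O)n (4 equiv), i-Pr2NH·CF3CO2H (1 equiv), CF3CO2H (10 mol%), THF, reflux
Reagents that add atoms: paraformaldehyde (formaldehyde), C=O
Why: Mannich reaction at the only enolisable (doubly activated benzylic) CH2 followed by E1cB loss of diisopropylamine gives the α-methylene ketone; with both phenols silylated neither ring closure nor phenolic aminomethylation can occur.

Step 6
Reactants: 9 2-[2-(tert-butyldimethylsilyloxy)-4-methoxyphenyl]-1-[4-methoxy-5-(3-methylbut-2-en-1-yl)-2-(triisopropylsilyloxy)phenyl]prop-2-en-1-one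
Product: 10 1-[2-hydroxy-4-methoxy-5-(3-methylbut-2-en-1-yl)phenyl]-2-(2-hydroxy-4-methoxyphenyl)prop-2-en-1-one
Conditions: HF·pyridine (excess), THF, 0 °C; pH 7 phosphate buffer work-up; used at once
Reagents that add atoms: none
Why: Fluoride-mediated Si–O cleavage in a weakly acidic medium removes both aryl silyl ethers without ever generating a phenoxide, so the hydrogen-bonded 2-hydroxyaryl enone is released without base-triggered racemic oxa-Michael closure.

Step 7
Reactants: 10 1-[2-hydroxy-4-methoxy-5-(3-methylbut-2-en-1-yl)phenyl]-2-(2-hydroxy-4-methoxyphenyl)prop-2-en-1-one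
Product: 11 (3S)-3-(2-hydroxy-4-methoxyphenyl)-7-methoxy-6-(3-methylbut-2-en-1-yl)-2,3-dihydro-4H-chromen-4-one
Conditions: 3-[3,5-bis(trifluoromethyl)anilino]-4-(6'-methoxycinchonan-9-ylamino)cyclobut-3-ene-1,2-dione (quinine- or quinidine-derived 9-epi squaramide, 5 mol%; the one that delivers the (3S) ketone), toluene (0.02 M), −30 °C; AcOH quench, rapid filtration through silica
Reagents that add atoms: none
Why: Proposed new method: an intramolecular oxa-Michael addition/enantioselective protonation cascade in which the quinuclidine nitrogen takes the proton of the chelated ring A phenol while the squaramide N–H pair binds the enone carbonyl, 6-endo-trig attack on the terminal CH2 forms the O1–C2 bond, and the squaramide-bound enolate is protonated at C3 on one face by the adjacent quinuclidinium N–H before it leaves the chiral pocket, which sets (3S) (the ring B 2-OH can serve as a further anchoring hydrogen bond); the closest known reaction types are cinchona thiourea/squaramide-catalysed intramolecular oxa-Michael cyclisations of 2-hydroxyaryl enones to flavanones and chromanones (stereocentre at the β-carbon) and bifunctional-amine-catalysed conjugate addition/enantioselective protonation of α-substituted acrylates, neither of which has been shown to set the α-aryl C3 centre of an isoflavanone.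

## Compound list

1 | 1-(5-bromo-2-hydroxy-4-methoxyphenyl)ethan-1-one | CC(=O)c1cc(Br)c(OC)cc1O | starting material
2 | tributyl(3-methylbut-2-en-1-yl)stannane | CCCC[Sn](CCCC)(CCCC)CC=C(C)C | starting material
3 | 1-[2-hydroxy-4-methoxy-5-(3-methylbut-2-en-1-yl)phenyl]ethan-1-one | CC(=O)c1cc(CC=C(C)C)c(OC)cc1O | intermediate
4 | 1-[4-methoxy-5-(3-methylbut-2-en-1-yl)-2-(triisopropylsilyloxy)phenyl]ethan-1-one | CC(=O)c1cc(CC=C(C)C)c(OC)cc1O[Si](C(C)C)(C(C)C)C(C)C | intermediate
5 | 2-bromo-5-methoxyphenol | COc1ccc(Br)c(O)c1 | starting material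
6 | (2-bromo-5-methoxyphenoxy)(tert-butyl)dimethylsilane | COc1ccc(Br)c(O[Si](C)(C)C(C)(C)C)c1 | intermediate
7 | 2-[2-(tert-butyldimethylsilyloxy)-4-methoxyphenyl]-1-[4-methoxy-5-(3-methylbut-2-en-1-yl)-2-(triisopropylsilyloxy)phenyl]ethan-1-one | COc1ccc(CC(=O)c2cc(CC=C(C)C)c(OC)cc2O[Si](C(C)C)(C(C)C)C(C)C)c(O[Si](C)(C)C(C)(C)C)c1 | intermediate
8 | racemic 2-[2-(tert-butyldimethylsilyloxy)-4-methoxyphenyl]-3-(diisopropylamino)-1-[4-methoxy-5-(3-methylbut-2-en-1-yl)-2-(triisopropylsilyloxy)phenyl]propan-1-one (Mannich base, not isolated) | COc1ccc(C(CN(C(C)C)C(C)C)C(=O)c2cc(CC=C(C)C)c(OC)cc2O[Si](C(C)C)(C(C)C)C(C)C)c(O[Si](C)(C)C(C)(C)C)c1 | intermediate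
9 | 2-[2-(tert-butyldimethylsilyloxy)-4-methoxyphenyl]-1-[4-methoxy-5-(3-methylbut-2-en-1-yl)-2-(triisopropylsilyloxy)phenyl]prop-2-en-1-one | C=C(C(=O)c1cc(CC=C(C)C)c(OC)cc1O[Si](C(C)C)(C(C)C)C(C)C)c1ccc(OC)cc1O[Si](C)(C)C(C)(C)C | intermediate
10 | 1-[2-hydroxy-4-methoxy-5-(3-methylbut-2-en-1-yl)phenyl]-2-(2-hydroxy-4-methoxyphenyl)prop-2-en-1-one | C=C(C(=O)c1cc(CC=C(C)C)c(OC)cc1O)c1ccc(OC)cc1O | intermediate
11 | (3S)-3-(2-hydroxy-4-methoxyphenyl)-7-methoxy-6-(3-methylbut-2-en-1-yl)-2,3-dihydro-4H-chromen-4-one | COc1ccc([C@H]2COc3cc(OC)c(CC=C(C)C)cc3C2=O)c(O)c1 | target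

## Step count and risks

Total step count: 7. Longest linear sequence: 6 (steps 1, 2, 4, 5, 6, 7).

Three steps most likely to fail:

**Step 7 (the proposed new cyclisation).** The risks are uncatalysed racemic closure, racemisation of the acidic C3–H of the product by the amine catalyst, and an unknown level of induction. The fallback uses known chemistry, sets out from 10 and returns at 11. Enone 10 is closed without stereocontrol (Et3N, 0.2 equiv, CH2Cl2, rt) to the racemic isoflavanone F1. Dynamic kinetic asymmetric transfer hydrogenation (RuCl[(S,S)-TsDPEN](p-cymene), 2 mol%, HCO2H/Et3N 1:1, EtOAc, 40 °C, acid-free work-up) reduces the ketone while C3 equilibrates through the enol and gives the cis-(3S,4S)-isoflavan-4-ol F2. Neutral oxidation of the benzylic alcohol (MnO2, CH2Cl2, rt) then restores the ketone with C3 untouched, giving 11.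

**Step 6 (release of the free enone).** The bisphenolic enone may close to racemic product or rearrange during desilylation or isolation. The fallback sets out from 9 and returns at 10, and avoids having the enone present while the phenols are freed. Luche reduction of 9 (NaBH4, CeCl3·7H2O, MeOH, 0 °C) gives the racemic allylic alcohol F3. Both silyl ethers are then removed with Bu4NF in THF at 0 °C, where base is harmless because there is no Michael acceptor, to give the triol F4. Chemoselective oxidation of the benzylic-allylic alcohol (MnO2, CH2Cl2, rt) releases 10 under neutral conditions.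

**Step 4 (α-arylation).** The ortho-silyloxy bromide is hindered, and the potassium enolates of 4 and 7 could trigger O-to-O silyl migration or silyl loss. The fallback sets out from 4 and returns at 7, and replaces the base-generated enolate by a neutral enol silane. Ketone 4 is converted (Me3SiOTf, Et3N, CH2Cl2, 0 °C) into the trimethylsilyl enol ether F5. This is arylated with 6 without Brønsted base through the tin enolate (PdCl2[P(o-tol)3]2, 3 mol%, Bu3SnF, 1.05 equiv, toluene, reflux) to give 7.

## Further compounds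

F1 | step 7 | racemic 3-(2-hydroxy-4-methoxyphenyl)-7-methoxy-6-(3-methylbut-2-en-1-yl)-2,3-dihydro-4H-chromen-4-one | COc1ccc(C2COc3cc(OC)c(CC=C(C)C)cc3C2=O)c(O)c1
F2 | step 7 | (3S,4S)-3-(2-hydroxy-4-methoxyphenyl)-7-methoxy-6-(3-methylbut-2-en-1-yl)-3,4-dihydro-2H-chromen-4-ol (cis) | COc1ccc([C@H]2COc3cc(OC)c(CC=C(C)C)cc3[C@H]2O)c(O)c1
F3 | step 6 | racemic 2-[2-(tert-butyldimethylsilyloxy)-4-methoxyphenyl]-1-[4-methoxy-5-(3-methylbut-2-en-1-yl)-2-(triisopropylsilyloxy)phenyl]prop-2-en-1-ol | COc1ccc(C(=C)C(O)c2cc(CC=C(C)C)c(OC)cc2O[Si](C(C)C)(C(C)C)C(C)C)c(O[Si](C)(C)C(C)(C)C)c1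
F4 | step 6 | racemic 2-[1-hydroxy-2-(2-hydroxy-4-methoxyphenyl)prop-2-en-1-yl]-5-methoxy-4-(3-methylbut-2-en-1-yl)phenol | COc1ccc(C(=C)C(O)c2cc(CC=C(C)C)c(OC)cc2O)c(O)c1
F5 | step 4 | [4-methoxy-5-(3-methylbut-2-en-1-yl)-2-(1-trimethylsilyloxyethenyl)phenoxy]triisopropylsilane | C=C(O[Si](C)(C)C)c1cc(CC=C(C)C)c(OC)cc1O[Si](C(C)C)(C(C)C)C(C)C
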